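## Structural features

The target 34 is a trans-fused hydrindane. A cyclohexane ring (C3a, C4, C5, C6, C7, C7a) and a cyclopentane ring (C7a, C1, C2, C3, C3a) share the C3a–C7a bond, and C3 carries a (1E)-2,6-dimethylhepta-1,5-dienyl chain (C1' to C6'). Five stereocentres are contiguous: C3 (chain β), C3a (H β) and C4 (tertiary carbinol, OH α and axial) on one side of the fusion bond, and the quaternary C7a (methyl α, axial) and C7 (bromine α, equatorial) on the other. The C4 hydroxyl is thus syn-axial to the angular methyl, bromine is cis to that methyl, and the chain is trans to C4 across the five-membered ring. The fragile groups are the secondary bromide next to a quaternary carbon (not accessible by substitution with inversion, lost under Pd/H2), the tertiary alcohol (dehydrates in acid) and two trisubstituted alkenes, one of fixed E geometry. This forces the order of late events: all hydrogenations before bromine, and the radical hydrogenation before the diene. The real difficulty is in the ring: the quaternary C7a, its 1,3 relationship to C4, its 1,2 relationship to C7, and the trans fusion. The key step uses the fact that the cyclopentane has one substituent only, on C3, and that C3a is bonded to a carbinol carbon C4 with methyl, oxygen and a two-carbon arm, which is the carbinol of (R)-linalool (1). Reading C3/C3a as an alkyne, C7a/C1 as an isopropenyl group and C2 as a carbonyl carbon turns both rings into a 1,7-enyne with one purchased stereocentre.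

## Logic of the disconnections

34 is cut at C5'=C6' into 31 and the ylide from 32. The terminal alkene has no geometry to control, and removing it last keeps the most sensitive alkene out of every earlier step. The chain shrinks to a C5' aldehyde. The forward olefination must tolerate the free C4 hydroxyl and the C7 bromide.

31 goes back through 30 to 27 and 28 by cutting C3'–C4' with transposition of the alkene. A sigmatropic rearrangement is the most dependable way to an E trisubstituted alkene beside a hindered ring carbon. The E alkene becomes a secondary allylic alcohol whose configuration is irrelevant. The forward step needs a chair transition state with the ring substituent equatorial, and a tertiary alcohol and a bromide that survive 135 °C.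

27 is cut at C1'–C2' into 25 and 26. The whole chain is thereby reduced to a formyl group on C3. The addition has to outrun enolisation of the α-branched aldehyde; the C3 configuration is the thermodynamically preferred one and is not at risk.

25 goes back through 24 to 23 by adjusting oxidation state and protection at C1' and C4. The chain alkenes must not exist while the C7 bromide is made. The forward steps need a fluoride deprotection that spares the bromide and an oxidation that touches only the primary alcohol.

23 is traced through 22 and 21 to 19 and 18: the C7–H bond (with C6–H) is removed and the bromide becomes a bromoalkene, then an enol triflate, then a ketone masked as a ketal. Substitution at neopentyl C7 is not viable, whereas a radical hydrogenation of the bromoalkene can put bromine equatorial. The demand is hydrogen delivery to C7 from the β face without loss of bromine.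

18 goes back through 17 and 16 to 14 by restoring the C2 carbonyl. This oxygen is what the ring-forming step leaves behind, and it also serves to equilibrate C3. The forward steps need epimerisation at C3 without β-elimination of the C1' oxygen, then a radical deoxygenation.

14 goes back to 13 by reintroducing the C3=C3a double bond. Forward, hydrogen has to add to the β face to give the trans fusion. The two axial α substituents on C7a and C4 are expected to enforce this.

13 is cut at C3a–C7a, C1–C2 and C2–C3, which opens both rings to the acyclic enyne 11. A bicycle with two fully substituted carbons becomes a chain with one stereocentre. The forward step has to insert a 1,1-disubstituted alkene to make quaternary C7a, and C4 has to control the face.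

11 goes back through 10 and 9 to 8: ketal, enone and allylic alcohol are successive forms of the epoxide. The epoxide has two roles, as the latent isopropenyl ketone and as the mask of the trisubstituted alkene during the earlier oxidative cleavage. The forward steps need proton loss from a methyl group and a ketalisation without conjugate addition.

8 is cut at C3–C1' to 6, and 6 at C3a≡C3 to 5, which comes from 3 by cleavage of the vinyl group. The vinyl group of the terpene thus becomes the alkyne, and C1' enters with its protecting group in one operation. The demands are that the vinyl group is the only alkene at the cleavage stage and that the epoxide survives base.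

3 goes back through 2 to 1. The hydroxyl must be capped before epoxidation, or it would open the epoxide to a cyclic ether. The epoxidation must choose the trisubstituted alkene.

## Other disconnections considered

Alternative 1: The cut is the C2=C3 bond of the cyclopentene carbaldehyde A3. It leads back to the dialdehyde A2 and, by rejoining C2 to C1', to the trans-fused bromo-octalinol A1, itself traceable to a quinone Diels–Alder adduct. The five-membered ring is thus treated as a contracted cyclohexene. Forward, ozonolysis of the ring alkene of A1 gives A2, and an amine–acid-catalysed intramolecular aldol condensation (C3 as nucleophile, C2 as electrophile) gives A3.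
- In favour: the four stereocentres of the six-membered ring are set on a decalin, where conformational control is classical. C1' appears directly as an aldehyde, so no protecting group at C1' and no removal of a C2 oxygen is needed; on these two points the alternative is the better plan. Conjugate reduction of A3 would lead to 25, so the last four steps are the same in both plans (equal).
- Against: A2 has two aldehydes and two enolisable carbons (C1 beside quaternary C7a, C3 beside C3a and the fully substituted C4). Neither is clearly favoured as the nucleophile, so regiochemical leakage is a real possibility. The bromide must be in place before ozonolysis, and installing it at C7 of A1 meets the same neopentyl problem as here, now with a ring alkene that a radical hydrogenation would not spare. The absolute configuration would rest on an enantioselective cycloaddition, not on a purchased centre.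
- Comparison: on mechanism the alternative is the better (polar, well-understood steps against a metal-mediated cyclisation at the edge of its scope). On structure the chosen plan is stronger, since its key step cannot give a regioisomer and C4 is bought. On step economy the two are expected to be about equal, because differentiating the two quinone-derived carbonyls and protecting the ring alkene costs what is saved at C2 and C1'.

Alternative 2: The cut is C3a–C7a together with C7–Br. The bromo ketone A6 opens to the acyclic chlorodiene A5, which would come from A4 (geranylacetone) by cleaving its terminal alkene to the acetal and turning the methyl ketone into the 2-chloroalkene. Forward, a bromonium donor (with a chiral Lewis-base catalyst for one enantiomer) attacks C7=C7a of A5, C3a of the chloroalkene closes the six-membered ring in a chair-like array, and water converts the chlorine-stabilised C4 cation into the ketone of A6.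
- In favour: C7–Br and quaternary C7a form in one step, and anti addition across the E alkene gives the right relative configuration (equatorial bromine cis to axial methyl). This is better than the chosen plan, which spends steps 14 to 17 on the same bromine. A5 is short to make.
- Against: only two of the five stereocentres are set. Enantiocontrol in bromonium cyclisations with a chloroalkene terminator is less secure than a chiral-pool centre. C3–C3a closure, chain addition at C3, trans fusion at C3a and the C4 methyl carbinol must all follow under substrate control. The bromide must survive these basic and organometallic steps, and a C3a enolate sits 1,3 to C7–Br, which invites cyclopropane formation.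
- Comparison: on structure the alternative is better for the C7/C7a pair, the chosen plan for C4 and for C3/C3a. On mechanism the cationic closure has firmer relative but weaker absolute control than the (2+2+1) reaction. On step economy the alternative is probably shorter, which is a point in its favour, at the price of carrying the fragile bromide from the start.

Alternative 3: The cuts are C3a–C4 and C7a–C7. The six-membered ring is folded back into the cyclobutene of A9, with C5 and C6 as the two methyl groups of the alkyne, and A9 goes back to A7 (3-methylcyclopent-2-enone) and A8 (but-2-yne). Forward, A7 bound to a chiral Lewis acid is irradiated with A8 to give the cis-fused (2+2) adduct A9. Later the cyclobutene bond would be cleaved to two methyl ketones whose methyl carbons must be joined (C5–C6) to unfold the ring.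
- In favour: quaternary C7a with absolute configuration arises from two feedstock compounds in one catalytic step. This is better than the chosen plan in brevity to the first stereocentre and in atom economy. C3 arrives as a ketone, a handle for the chain.
- Against: the fusion of A9 is necessarily cis, and C3a has the configuration opposite to 34, so it must be inverted later against an uncertain thermodynamic bias. Unfolding needs an oxidative cleavage and a C5–C6 coupling of two methyl ketones beside a third ketone, and three ketones (C3, C4, C7) must be told apart. The chain has to be attached to a ketone carbon that ends as CH, and the C4 methyl carbinol is still to be made.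
- Comparison: on structure the alternative reaches C7a faster but holds none of the C4 substitution, which the chosen plan has from its first compound. On mechanism the two are equal in plausibility, each at a demanding point of its scope. On step economy the alternative is at best equal, since unfolding, ketone differentiation, C3a inversion and the same C7 ketone-to-bromide sequence (equal in both plans) must follow.

Key step: step 9

Conventions and assumptions:
- Bicyclic compounds carry the indane locants of 34. Carbons of acyclic intermediates are called by the locants they will have in 34, and chain carbons are C1' to C6' from the ring outward.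
- α is the face of the C7a methyl group, β the opposite face.
- (R)-(−)-linalool of high enantiomeric purity is assumed. Its stereocentre is never touched and becomes C4 (R) of 34. The cis relationship between the C4 oxygen and the C7a methyl group required of 13 is the one present in 34.
- Compounds 3 to 9 (oxirane or carbinol carbon), 16 (C2) and 27 (C1') are epimer mixtures at a carbon that later becomes sp2 or CH2. This has no consequence.
- Design change relative to an enyne with an aryl silyl ether at C1': C1' carries a triisopropylsilyl ether, brought in together with the carbon atom by the commercial reagent (chloromethoxy)triisopropylsilane. It has no aryl ring (safe under forcing hydrogenation), is a poorer leaving group in the enolate step, and survives the ketal hydrolysis.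
- 26 is bought as a THF solution.

Step 1
Reactants: 1 (R)-linalool
Product: 2 triethyl{[(3R)-3,7-dimethylocta-1,6-dien-3-yl]oxy}silane
Conditions: Et3SiOTf, 2,6-lutidine, CH2Cl2, −78 → 0 °C
Reagents that add atoms: triethylsilyl trifluoromethanesulfonate, CC[Si](CC)(CC)OS(=O)(=O)C(F)(F)F
Why: Silyl ether formation on the tertiary alcohol with a silyl triflate and a hindered base; the cap stops the hydroxyl from opening the epoxide made next, and the stereocentre is not involved.

Step 2
Reactants: 2 linalool triethylsilyl ether
Product: 3 triethyl{[(3R)-5-(3,3-dimethyloxiran-2-yl)-3-methylpent-1-en-3-yl]oxy}silane (both oxirane epimers)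
Conditions: mCPBA, NaHCO3, CH2Cl2, 0 °C
Reagents that add atoms: 3-chloroperoxybenzoic acid, OOC(=O)c1cccc(Cl)c1
Why: Prilezhaev epoxidation; the electron-rich trisubstituted alkene should react far faster than the monosubstituted vinyl group beside the C–O carbon. The new oxirane centre is erased later.

Step 3
Reactants: 3 epoxy silyl ether
Product: 5 (2R)-4-(3,3-dimethyloxiran-2-yl)-2-methyl-2-(triethylsilyloxy)butanal, via secondary ozonide 4 (not isolated)
Conditions: O3, CH2Cl2, −78 °C; then PPh3, −78 °C → rt
Reagents that add atoms: ozone, [O-][O+]=O
Why: Ozonolysis (Criegee mechanism) of the only remaining alkene with reductive work-up; the α-carbon is fully substituted, so the aldehyde cannot epimerise.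

Step 4
Reactants: 5 α-silyloxy aldehyde
Product: 6 triethyl{[(3R)-5-(3,3-dimethyloxiran-2-yl)-3-methylpent-1-yn-3-yl]oxy}silane
Conditions: dimethyl (1-diazo-2-oxopropyl)phosphonate, K2CO3, MeOH, 0 °C → rt
Reagents that add atoms: dimethyl (1-diazo-2-oxopropyl)phosphonate, COP(=O)(OC)C(=[N+]=[N-])C(C)=O
Why: Seyferth–Gilbert homologation in its Ohira–Bestmann form adds the future C3 and gives the terminal alkyne; the non-enolisable aldehyde and the epoxide tolerate carbonate in methanol.

Step 5
Reactants: 6 terminal alkyne
Product: 8 (4R)-6-(3,3-dimethyloxiran-2-yl)-4-methyl-4-(triethylsilyloxy)-1-(triisopropylsilyloxy)hex-2-yne, via lithium acetylide 7 (not isolated)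
Conditions: n-BuLi, THF, −78 °C; then i-Pr3SiOCH2Cl, −78 → 0 °C
Reagents that add atoms: (chloromethoxy)triisopropylsilane, CC(C)[Si](OCCl)(C(C)C)C(C)C
Why: Alkylation of a lithium acetylide with an α-chloro ether (substitution at an oxocarbenium-like carbon) forms C3–C1' and brings C1' in already protected; without a Lewis acid the acetylide should leave the trisubstituted epoxide alone at this temperature.

Step 6
Reactants: 8 epoxy alkyne
Product: 9 (6R)-2,6-dimethyl-6-(triethylsilyloxy)-9-(triisopropylsilyloxy)non-1-en-7-yn-3-ol (both carbinol epimers)
Conditions: Al(Oi-Pr)3 (2 equiv), toluene, 110 °C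
Reagents that add atoms: none
Why: Aluminium-alkoxide-promoted isomerisation of an epoxide to an allylic alcohol; the C–O bond at the more substituted oxirane carbon opens while a methyl proton passes to an isopropoxide ligand through a six-membered transition state, which gives the isopropenyl carbinol.

Step 7
Reactants: 9 isopropenyl carbinol
Product: 10 (6R)-2,6-dimethyl-6-(triethylsilyloxy)-9-(triisopropylsilyloxy)non-1-en-7-yn-3-one
Conditions: Dess–Martin periodinane, NaHCO3, CH2Cl2, 0 °C → rt
Reagents that add atoms: none
Why: Dess–Martin oxidation of the secondary allylic alcohol under buffered, neutral conditions that keep both silyl ethers; the two carbinol epimers converge.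

Step 8
Reactants: 10 isopropenyl ketone
Product: 11 2-[(3R)-3-methyl-3-(triethylsilyloxy)-6-(triisopropylsilyloxy)hex-4-yn-1-yl]-2-(prop-1-en-2-yl)-1,3-dioxolane
Conditions: (Me3SiOCH2)2, Me3SiOTf (5 mol%), CH2Cl2, −78 → −20 °C; pyridine quench
Reagents that add atoms: 1,2-bis(trimethylsilyloxy)ethane, C[Si](C)(C)OCCO[Si](C)(C)C
Why: Silyl-triflate-catalysed ketalisation with the bis-silyl ether of the diol, an aprotic low-temperature method that ketalises enones without conjugate addition; the 1,1-disubstituted alkene has no position to migrate to, and the silyl ethers should survive the catalytic acid.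

Step 9
Reactants: 11 ketal enyne
Product: 13 (4R,7aS)-7,7-ethylenedioxy-4,7a-dimethyl-4-(triethylsilyloxy)-3-[(triisopropylsilyloxy)methyl]-1,4,5,6,7,7a-hexahydro-2H-inden-2-one, via dicobalt hexacarbonyl alkyne complex 12 (not isolated)
Conditions: Co2(CO)8 (1.1 equiv), CH2Cl2, rt; then N-methylmorpholine N-oxide (8 equiv), 0 °C → rt
Reagents that add atoms: dicobalt octacarbonyl (donor of the C2 carbonyl), [C-]#[O+].[C-]#[O+].[C-]#[O+].[C-]#[O+].[C-]#[O+].[C-]#[O+].[C-]#[O+].[C-]#[O+].[Co].[Co]
Why: Intramolecular Pauson–Khand reaction, the cobalt-mediated (2+2+1) cycloaddition of a 1,7-enyne; the closest known reaction type is the amine-N-oxide-promoted cyclisation of tether-substituted 1,7-enynes, including those with 1,1-disubstituted alkenes. Co2(CO)8 binds the alkyne as complex 12, the N-oxide removes a CO ligand as CO2, and the freed site takes up the isopropenyl group, which inserts into the Co–C3a bond with its substituted carbon (C3a–C7a); CO then inserts into the Co–C1 bond (C1–C2) and reductive elimination joins C2 to C3. The six-membered ring thus closes by migratory insertion across the four-atom tether C4–C5–C6–C7 (exo with respect to the alkene, C1 staying outside that ring), the five-membered ring by carbonyl insertion and reductive elimination at cobalt. Regiochemistry is fixed by the tether, and the fully substituted C4 together with the ketal carbon C7 supplies the Thorpe–Ingold compression a 1,7-enyne needs. The one new stereocentre, C7a, is controlled by C4: in the chair-like arrangement of the tether the C7a methyl must be axial and syn-axial to one C4 substituent, and the chair with the C4 oxygen axial and the C4 methyl equatorial (one oxygen/methyl contact) should be preferred over the chair with two syn-axial methyl groups and the silyloxy group pushed against the cobalt cluster. This places the C7a methyl cis to the C4 oxygen, as in 34. No chemoselectivity is needed, since 11 contains a single alkyne and a single alkene.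

Step 10
Reactants: 13 bicyclic enone
Product: 14 7,7-ethylenedioxy-4β,7aα-dimethyl-4α-(triethylsilyloxy)-3α-[(triisopropylsilyloxy)methyl]-3aβ-H-octahydroinden-2-one
Conditions: H2 (50 bar), 10% Pd/C, EtOAc, rt
Reagents that add atoms: none
Why: Heterogeneous catalytic hydrogenation (syn addition); the α face of C3=C3a is screened by the axial C7a methyl and the axial C4 silyloxy group on the two carbons flanking C3a. Both hydrogens should therefore arrive on the β face, which sets H-3a anti to the angular methyl (trans fusion) and leaves the C3 substituent α for the moment.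

Step 11
Reactants: 14 3α ketone
Product: 16 7,7-ethylenedioxy-4β,7aα-dimethyl-4α-(triethylsilyloxy)-3β-[(triisopropylsilyloxy)methyl]-3aβ-H-octahydroinden-2-ol (C2 epimers), via 3β-epimeric ketone 15 (not isolated)
Conditions: K2CO3 (0.5 equiv), MeOH, rt; then NaBH4, 0 °C
Reagents that add atoms: none
Why: Base-mediated epimerisation through the C2 enolate, then borohydride reduction. In 14 the C3 substituent is cis to the fully substituted C4 on the five-membered ring, so equilibration should strongly favour 15, where it is β and trans to C4 as in 34. Fast reprotonation in methanol should outrun loss of the hindered trialkylsilanolate, and the C2 carbinol configuration is irrelevant.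

Step 12
Reactants: 16 C2 alcohol
Product: 17 O-{7,7-ethylenedioxy-4β,7aα-dimethyl-4α-(triethylsilyloxy)-3β-[(triisopropylsilyloxy)methyl]-3aβ-H-octahydroinden-2-yl} 1H-imidazole-1-carbothioate
Conditions: 1,1'-thiocarbonyldiimidazole, DMAP (cat.), 1,2-dichloroethane, 70 °C
Reagents that add atoms: 1,1'-thiocarbonyldiimidazole, S=C(n1ccnc1)n1ccnc1
Why: Thioacylation of the secondary alcohol, the first half of a Barton–McCombie deoxygenation; the neutral conditions avoid an alkoxide that could pull the neighbouring silyl group over from the C1' oxygen.

Step 13
Reactants: 17 thiocarbonylimidazolide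
Product: 18 7,7-ethylenedioxy-4β,7aα-dimethyl-4α-(triethylsilyloxy)-3β-[(triisopropylsilyloxy)methyl]-3aβ-H-octahydroindene
Conditions: Bu3SnH, AIBN (cat.), toluene, 110 °C
Reagents that add atoms: none
Why: Barton–McCombie radical deoxygenation: the stannyl radical adds to C=S, the C2–O bond fragments and the secondary C2 radical takes hydrogen from the stannane; no stereocentre is formed or disturbed.

Step 14
Reactants: 18 ketal
Product: 19 4β,7aα-dimethyl-4α-(triethylsilyloxy)-3β-[(triisopropylsilyloxy)methyl]-3aβ-H-octahydroinden-7-one
Conditions: PPTS (0.3 equiv), acetone/H2O (9:1), 55 °C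
Reagents that add atoms: water, O
Why: Acid-catalysed ketal hydrolysis; pyridinium tosylate is weak enough that the hindered tertiary triethylsilyl ether and the primary triisopropylsilyl ether should remain in place.

Step 15
Reactants: 19 C7 ketone
Product: 21 4β,7aα-dimethyl-4α-(triethylsilyloxy)-3β-[(triisopropylsilyloxy)methyl]-3aβ-H-2,3,3a,4,5,7a-hexahydro-1H-inden-7-yl trifluoromethanesulfonate, via potassium enolate 20 (not isolated)
Conditions: KN(SiMe3)2, THF, −78 °C; then PhNTf2, −78 → 0 °C
Reagents that add atoms: N-phenylbis(trifluoromethanesulfonimide), O=S(=O)(N(c1ccccc1)S(=O)(=O)C(F)(F)F)C(F)(F)F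
Why: Enol triflate formation; the base can deprotonate only C6 because C7a is quaternary, and the enolate is sulfonylated on oxygen, so the C6=C7 regiochemistry is unambiguous.

Step 16
Reactants: 21 enol triflate
Product: 22 7-bromo-4β,7aα-dimethyl-4α-(triethylsilyloxy)-3β-[(triisopropylsilyloxy)methyl]-3aβ-H-2,3,3a,4,5,7a-hexahydro-1H-indene
Conditions: Ni(cod)2 (10 mol%), LiBr (3 equiv), DMA/THF (1:3), rt
Reagents that add atoms: lithium bromide, [Li+].[Br-]
Why: Nickel-catalysed conversion of an enol triflate into an alkenyl bromide: zerovalent nickel inserts into the C7–O bond, triflate is exchanged for bromide and C–Br reductive elimination follows; no stereocentre is involved.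

Step 17
Reactants: 22 bromoalkene
Product: 23 7α-bromo-4β,7aα-dimethyl-4α-(triethylsilyloxy)-3β-[(triisopropylsilyloxy)methyl]-3aβ-H-octahydroindene
Conditions: Mn(dpm)3 (10 mol%; dpm = dipivaloylmethanate), PhSiH3, t-BuOOH, i-PrOH, rt
Reagents that add atoms: none
Why: Metal-hydride hydrogen-atom-transfer hydrogenation (Mukaiyama-type), a radical method that reduces haloalkenes to alkyl halides where Pd/H2 would cleave the C–Br bond. Hydrogen-atom transfer to C6 gives the bromine-stabilised C7 radical, which should take its second hydrogen on the β face, anti to the axial C7a methyl. Bromine then ends equatorial, α and cis to the methyl, which is also the thermodynamically preferred arrangement.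

Step 18
Reactants: 23 bis-silyl ether
Product: 24 7α-bromo-3β-(hydroxymethyl)-4β,7aα-dimethyl-3aβ-H-octahydroinden-4α-ol
Conditions: Bu4NF (3 equiv), THF, 0 °C → rt
Reagents that add atoms: none
Why: Fluoride-mediated cleavage of both silyl ethers; the equatorial bromide on the rigid trans-hydrindane has no anti-periplanar hydrogen and sits on a neopentyl-type carbon, so neither elimination nor substitution is expected.

Step 19
Reactants: 24 diol
Product: 25 7α-bromo-4α-hydroxy-4β,7aα-dimethyl-3aβ-H-octahydroindene-3β-carbaldehyde
Conditions: Dess–Martin periodinane, NaHCO3, CH2Cl2, 0 °C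
Reagents that add atoms: none
Why: Dess–Martin oxidation; only the primary alcohol can be oxidised. The tertiary C4 hydroxyl is inert and cannot form a lactol with the aldehyde, because C1' and C4 are trans on the five-membered ring.

Step 20
Reactants: 25 hydroxy aldehyde; 26 isopropenylmagnesium bromide
Product: 27 7α-bromo-3β-(1-hydroxy-2-methylprop-2-en-1-yl)-4β,7aα-dimethyl-3aβ-H-octahydroinden-4α-ol (both C1' epimers)
Conditions: THF, −78 → 0 °C (3 equiv of 26); aq. NH4Cl
Reagents that add atoms: none
Why: Grignard 1,2-addition forms C1'–C2'; one equivalent is consumed by the tertiary hydroxyl. The new carbinol centre is destroyed in the next step, so its configuration does not matter.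

Step 21
Reactants: 27 allylic alcohol; 28 triethyl orthoacetate
Product: 30 ethyl (4E)-5-(7α-bromo-4α-hydroxy-4β,7aα-dimethyl-3aβ-H-octahydroinden-3β-yl)-4-methylpent-4-enoate, via mixed ketene acetal 29 (not isolated)
Conditions: EtCO2H (cat.), neat 28, 135 °C, removal of EtOH
Reagents that add atoms: none
Why: Johnson–Claisen rearrangement: alcohol exchange gives the ketene acetal, and its chair-like [3,3] transition state keeps the bulky ring substituent equatorial, since an axial one would clash with the ethoxy group. The new C1'=C2' bond should therefore be E while C3'–C4' forms; the hindered tertiary hydroxyl should do no more than exchange reversibly.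

Step 22
Reactants: 30 ethyl ester
Product: 31 (4E)-5-(7α-bromo-4α-hydroxy-4β,7aα-dimethyl-3aβ-H-octahydroinden-3β-yl)-4-methylpent-4-enal
Conditions: i-Bu2AlH (2.2 equiv), CH2Cl2, −78 °C; aq. potassium sodium tartrate
Reagents that add atoms: none
Why: Partial reduction of the ester with a dialkylaluminium hydride at low temperature; the tetrahedral aluminium hemiacetal persists until work-up, and the first equivalent is used up by the hydroxyl group.

Step 23
Reactants: 31 aldehyde; 32 isopropyltriphenylphosphonium iodide
Product: 34 (3S,3aS,4R,7S,7aS)-7-bromo-3-[(1E)-2,6-dimethylhepta-1,5-dien-1-yl]-4,7a-dimethyloctahydro-1H-inden-4-ol, via isopropylidenetriphenylphosphorane 33 (not isolated)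
Conditions: n-BuLi, THF, 0 °C (ylide from 32, 3 equiv); then 31, −78 °C → rt
Reagents that add atoms: none
Why: Wittig olefination with a non-stabilised ylide forms C5'=C6'; the new alkene carries two identical methyl groups, so no geometry has to be controlled, and excess ylide covers the free hydroxyl.

## Compound list

1 | (R)-linalool, (3R)-3,7-dimethylocta-1,6-dien-3-ol | C=C[C@](C)(O)CCC=C(C)C | starting material
2 | triethyl{[(3R)-3,7-dimethylocta-1,6-dien-3-yl]oxy}silane | C=C[C@](C)(O[Si](CC)(CC)CC)CCC=C(C)C | intermediate
3 | triethyl{[(3R)-5-(3,3-dimethyloxiran-2-yl)-3-methylpent-1-en-3-yl]oxy}silane (oxirane epimers) | C=C[C@](C)(O[Si](CC)(CC)CC)CCC1OC1(C)C | intermediate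
4 | secondary ozonide of 3, 3-[(2R)-4-(3,3-dimethyloxiran-2-yl)-2-(triethylsilyloxy)butan-2-yl]-1,2,4-trioxolane | C1OC(OO1)[C@](C)(O[Si](CC)(CC)CC)CCC2OC2(C)C | intermediate (not isolated)
5 | (2R)-4-(3,3-dimethyloxiran-2-yl)-2-methyl-2-(triethylsilyloxy)butanal | O=C[C@](C)(O[Si](CC)(CC)CC)CCC1OC1(C)C | intermediate
6 | triethyl{[(3R)-5-(3,3-dimethyloxiran-2-yl)-3-methylpent-1-yn-3-yl]oxy}silane | C#C[C@](C)(O[Si](CC)(CC)CC)CCC1OC1(C)C | intermediate
7 | lithium acetylide of 6 | [Li]C#C[C@](C)(O[Si](CC)(CC)CC)CCC1OC1(C)C | intermediate (not isolated)
8 | (4R)-6-(3,3-dimethyloxiran-2-yl)-4-methyl-4-(triethylsilyloxy)-1-(triisopropylsilyloxy)hex-2-yne | CC(C)[Si](OCC#C[C@](C)(O[Si](CC)(CC)CC)CCC1OC1(C)C)(C(C)C)C(C)C | intermediate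
9 | (6R)-2,6-dimethyl-6-(triethylsilyloxy)-9-(triisopropylsilyloxy)non-1-en-7-yn-3-ol (C3 epimers) | C=C(C)C(O)CC[C@@](C)(O[Si](CC)(CC)CC)C#CCO[Si](C(C)C)(C(C)C)C(C)C | intermediate
10 | (6R)-2,6-dimethyl-6-(triethylsilyloxy)-9-(triisopropylsilyloxy)non-1-en-7-yn-3-one | C=C(C)C(=O)CC[C@@](C)(O[Si](CC)(CC)CC)C#CCO[Si](C(C)C)(C(C)C)C(C)C | intermediate
11 | 2-[(3R)-3-methyl-3-(triethylsilyloxy)-6-(triisopropylsilyloxy)hex-4-yn-1-yl]-2-(prop-1-en-2-yl)-1,3-dioxolane | C=C(C)C1(OCCO1)CC[C@@](C)(O[Si](CC)(CC)CC)C#CCO[Si](C(C)C)(C(C)C)C(C)C | intermediate
12 | μ-alkyne hexacarbonyldicobalt complex of 11 | C=C(C)C1(OCCO1)CC[C@@](C)(O[Si](CC)(CC)CC)C23C4(CO[Si](C(C)C)(C(C)C)C(C)C)[Co]2(=C=O)(=C=O)(=C=O)[Co]34(=C=O)(=C=O)=C=O | intermediate (not isolated)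
13 | (4R,7aS)-7,7-ethylenedioxy-4,7a-dimethyl-4-(triethylsilyloxy)-3-[(triisopropylsilyloxy)methyl]-1,4,5,6,7,7a-hexahydro-2H-inden-2-one (C3=C3a; 7a-CH3 cis to 4-O) | O=C1C[C@]2(C)C3(OCCO3)CC[C@@](C)(O[Si](CC)(CC)CC)C2=C1CO[Si](C(C)C)(C(C)C)C(C)C | intermediate
14 | 7,7-ethylenedioxy-4β,7aα-dimethyl-4α-(triethylsilyloxy)-3α-[(triisopropylsilyloxy)methyl]-3aβ-H-octahydroinden-2-one | CC(C)[Si](OC[C@H]1C(=O)C[C@]2(C)C3(OCCO3)CC[C@@](C)(O[Si](CC)(CC)CC)[C@@H]12)(C(C)C)C(C)C | intermediate
15 | 3β epimer of 14 (3β-CH2OSi, H-3 α) | CC(C)[Si](OC[C@@H]1C(=O)C[C@]2(C)C3(OCCO3)CC[C@@](C)(O[Si](CC)(CC)CC)[C@@H]12)(C(C)C)C(C)C | intermediate (not isolated)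
16 | 7,7-ethylenedioxy-4β,7aα-dimethyl-4α-(triethylsilyloxy)-3β-[(triisopropylsilyloxy)methyl]-3aβ-H-octahydroinden-2-ol (C2 epimers) | CC(C)[Si](OC[C@@H]1C(O)C[C@]2(C)C3(OCCO3)CC[C@@](C)(O[Si](CC)(CC)CC)[C@@H]12)(C(C)C)C(C)C | intermediate
17 | O-(hydrindan-2-yl) 1H-imidazole-1-carbothioate of 16 | CC(C)[Si](OC[C@@H]1C(OC(=S)n4ccnc4)C[C@]2(C)C3(OCCO3)CC[C@@](C)(O[Si](CC)(CC)CC)[C@@H]12)(C(C)C)C(C)C | intermediate
18 | 7,7-ethylenedioxy-4β,7aα-dimethyl-4α-(triethylsilyloxy)-3β-[(triisopropylsilyloxy)methyl]-3aβ-H-octahydroindene | CC(C)[Si](OC[C@@H]1CC[C@]2(C)C3(OCCO3)CC[C@@](C)(O[Si](CC)(CC)CC)[C@@H]12)(C(C)C)C(C)C | intermediate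
19 | 4β,7aα-dimethyl-4α-(triethylsilyloxy)-3β-[(triisopropylsilyloxy)methyl]-3aβ-H-octahydroinden-7-one | CC(C)[Si](OC[C@@H]1CC[C@]2(C)C(=O)CC[C@@](C)(O[Si](CC)(CC)CC)[C@@H]12)(C(C)C)C(C)C | intermediate
20 | potassium C6=C7 enolate of 19 | CC(C)[Si](OC[C@@H]1CC[C@]2(C)C(O[K])=CC[C@@](C)(O[Si](CC)(CC)CC)[C@@H]12)(C(C)C)C(C)C | intermediate (not isolated)
21 | C7 enol triflate of 19 (C6=C7) | CC(C)[Si](OC[C@@H]1CC[C@]2(C)C(OS(=O)(=O)C(F)(F)F)=CC[C@@](C)(O[Si](CC)(CC)CC)[C@@H]12)(C(C)C)C(C)C | intermediate
22 | 7-bromo-4β,7aα-dimethyl-4α-(triethylsilyloxy)-3β-[(triisopropylsilyloxy)methyl]-3aβ-H-2,3,3a,4,5,7a-hexahydro-1H-indene | CC(C)[Si](OC[C@@H]1CC[C@]2(C)C(Br)=CC[C@@](C)(O[Si](CC)(CC)CC)[C@@H]12)(C(C)C)C(C)C | intermediate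
23 | 7α-bromo-4β,7aα-dimethyl-4α-(triethylsilyloxy)-3β-[(triisopropylsilyloxy)methyl]-3aβ-H-octahydroindene | CC(C)[Si](OC[C@@H]1CC[C@]2(C)[C@@H](Br)CC[C@@](C)(O[Si](CC)(CC)CC)[C@@H]12)(C(C)C)C(C)C | intermediate
24 | 7α-bromo-3β-(hydroxymethyl)-4β,7aα-dimethyl-3aβ-H-octahydroinden-4α-ol | OC[C@@H]1CC[C@]2(C)[C@@H](Br)CC[C@@](C)(O)[C@@H]12 | intermediate
25 | 7α-bromo-4α-hydroxy-4β,7aα-dimethyl-3aβ-H-octahydroindene-3β-carbaldehyde | O=C[C@@H]1CC[C@]2(C)[C@@H](Br)CC[C@@](C)(O)[C@@H]12 | intermediate
26 | isopropenylmagnesium bromide | C=C(C)[Mg]Br | starting material
27 | 7α-bromo-3β-(1-hydroxy-2-methylprop-2-en-1-yl)-4β,7aα-dimethyl-3aβ-H-octahydroinden-4α-ol (C1' epimers) | C=C(C)C(O)[C@@H]1CC[C@]2(C)[C@@H](Br)CC[C@@](C)(O)[C@@H]12 | intermediate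
28 | triethyl orthoacetate | CCOC(C)(OCC)OCC | starting material
29 | mixed ketene acetal of 27 (1-ethoxyvinyl ether at the C1' oxygen) | C=C(OCC)OC(C(C)=C)[C@@H]1CC[C@]2(C)[C@@H](Br)CC[C@@](C)(O)[C@@H]12 | intermediate (not isolated)
30 | ethyl (4E)-5-(7α-bromo-4α-hydroxy-4β,7aα-dimethyl-3aβ-H-octahydroinden-3β-yl)-4-methylpent-4-enoate | CCOC(=O)CC/C(C)=C/[C@@H]1CC[C@]2(C)[C@@H](Br)CC[C@@](C)(O)[C@@H]12 | intermediate
31 | (4E)-5-(7α-bromo-4α-hydroxy-4β,7aα-dimethyl-3aβ-H-octahydroinden-3β-yl)-4-methylpent-4-enal | O=CCC/C(C)=C/[C@@H]1CC[C@]2(C)[C@@H](Br)CC[C@@](C)(O)[C@@H]12 | intermediate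
32 | isopropyltriphenylphosphonium iodide | CC(C)[P+](c1ccccc1)(c1ccccc1)c1ccccc1.[I-] | starting material
33 | isopropylidenetriphenylphosphorane | CC(C)=P(c1ccccc1)(c1ccccc1)c1ccccc1 | intermediate (not isolated)
34 | (3S,3aS,4R,7S,7aS)-7-bromo-3-[(1E)-2,6-dimethylhepta-1,5-dien-1-yl]-4,7a-dimethyloctahydro-1H-inden-4-ol | CC(C)=CCC/C(C)=C/[C@@H]1CC[C@]2(C)[C@@H](Br)CC[C@@](C)(O)[C@@H]12 | target

## Step count and least certain steps

Total: 23 steps. Longest linear sequence: 23 steps, from 1 to 34; 26, 28 and 32 are purchased and enter in steps 20, 21 and 23.

Step 9 (key step). The most likely failure is a stalled alkene insertion: the cobalt cluster sits beside the fully substituted C4, the alkene is 1,1-disubstituted, and the ring being closed is six-membered, so the complex may decompose before it cyclises. A second risk is weak facial discrimination at C7a if the preference of the chair for an axial oxygen over an axial methyl is small. Fallback: from 11, a titanocene-catalysed carbonylative enyne cyclisation (Cp2Ti(CO)2 cat., CO 1.2 bar, toluene, 90 °C) would lead to 13 through a mononuclear titanacyclopentene, in which the alkyne is not buried in a two-metal cluster next to C4. It forms the same three bonds by a different metallacycle and returns to the route at 13. No compound outside the list is made (F0).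

Step 10. Hydrogen uptake may be very slow at a tetrasubstituted alkene flanked by two fully substituted carbons, and prolonged exposure invites hydrogenolysis of the allylic C1'–O bond or some delivery on the α face.

Step 11. The C2 enolate needed for epimerisation can also expel the C1' silyloxy group (E1cB), which would destroy the C1' handle. Fallback: from 14, equilibration through the enol and not the enolate (camphorsulfonic acid cat., dry CH2Cl2, rt), since the enol cannot push the β-oxygen out as an anion. Compound 15 would then be isolated and reduced separately (NaBH4, MeOH, 0 °C), returning to the route at 16. No compound outside the list is made (F0).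

Step 5. The acetylide may attack silicon instead of the chloromethyl carbon, or the alkylation may be slow with this hindered reagent. Fallback: from 6, deprotonation (n-BuLi, THF, −78 °C) and addition to paraformaldehyde would give (4R)-6-(3,3-dimethyloxiran-2-yl)-4-methyl-4-(triethylsilyloxy)hex-2-yn-1-ol F1; silylation (i-Pr3SiCl, imidazole, DMF) then returns to the route at 8, at the cost of one step.

Step 16. Oxidative addition at the C7 triflate beside quaternary C7a may be sluggish, with protodetriflation to the alkene as the competing process. Fallback: from 21, palladium-catalysed stannylation (Pd(PPh3)4, Me3SnSnMe3, LiCl, THF, 65 °C) would give the alkenylstannane 4β,7aα-dimethyl-4α-(triethylsilyloxy)-3β-[(triisopropylsilyloxy)methyl]-7-(trimethylstannyl)-3aβ-H-2,3,3a,4,5,7a-hexahydro-1H-indene F2; bromodestannylation (N-bromosuccinimide, CH2Cl2, 0 °C) returns to the route at 22.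

Step 17. Bromine may be lost, either by hydrogen-atom transfer to C7 followed by β-scission of the C–Br bond or by over-reduction, and some hydrogen may reach C7 from the α face to give the axial bromide. Fallback: from 22, heterogeneous hydrogenation over rhodium (H2 1 bar, 5% Rh/Al2O3, EtOAc, rt), a surface syn addition known to spare vinylic halides better than palladium and expected on the open β face. It returns to the route at 23 and makes no compound outside the list (F0).

## Further compounds

F0 | step 9 | none | none
F0 | step 11 | none | none
F1 | step 5 | (4R)-6-(3,3-dimethyloxiran-2-yl)-4-methyl-4-(triethylsilyloxy)hex-2-yn-1-ol | OCC#C[C@](C)(O[Si](CC)(CC)CC)CCC1OC1(C)C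
F2 | step 16 | 4β,7aα-dimethyl-4α-(triethylsilyloxy)-3β-[(triisopropylsilyloxy)methyl]-7-(trimethylstannyl)-3aβ-H-2,3,3a,4,5,7a-hexahydro-1H-indene | CC(C)[Si](OC[C@@H]1CC[C@]2(C)C([Sn](C)(C)C)=CC[C@@](C)(O[Si](CC)(CC)CC)[C@@H]12)(C(C)C)C(C)C
F0 | step 17 | none | none
A1 | alternative 1 | trans-fused 8-bromo-5,8a-dimethyl-1,4,4a,5,6,7,8,8a-octahydronaphthalen-5-ol, ring configurations as in 34 | C1C=CC[C@]2(C)[C@@H](Br)CC[C@@](C)(O)[C@@H]12
A2 | alternative 1 | 2,2'-(4-bromo-1-hydroxy-1,3-dimethylcyclohexane-2,3-diyl)diacetaldehyde, ring configurations as in 34 | O=CC[C@]1(C)[C@@H](Br)CC[C@@](C)(O)[C@H]1CC=O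
A3 | alternative 1 | 7-bromo-4-hydroxy-4,7a-dimethyl-3a,4,5,6,7,7a-hexahydro-1H-indene-3-carbaldehyde (C2=C3) | O=CC1=CC[C@]2(C)[C@@H](Br)CC[C@@](C)(O)[C@@H]12
A4 | alternative 2 | geranylacetone, (5E)-6,10-dimethylundeca-5,9-dien-2-one | CC(C)=CCC/C(C)=C/CCC(C)=O
A5 | alternative 2 | (5E)-2-chloro-9,9-dimethoxy-6-methylnona-1,5-diene | COC(OC)CC/C(C)=C/CCC(Cl)=C
A6 | alternative 2 | 4-bromo-3-(3,3-dimethoxypropyl)-3-methylcyclohexan-1-one, bromine cis to methyl | COC(OC)CC[C@]1(C)[C@@H](Br)CCC(=O)C1
A7 | alternative 3 | 3-methylcyclopent-2-en-1-one | CC1=CC(=O)CC1
A8 | alternative 3 | but-2-yne | CC#CC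
A9 | alternative 3 | cis-fused 5,6,7-trimethylbicyclo[3.2.0]hept-6-en-2-one | CC1=C(C)[C@@]2(C)CCC(=O)[C@@H]12
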